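The route rests on one disconnection: the 2,5-dihydrofuran (O, C2, C1, C15, C16; cembrane numbering) is opened at O–C16 and stripped of C17, which reveals C2–C1=C15–C16 as a latent α-hydroxy allene. The key step, a palladium-catalysed oxidative cyclisation–methoxycarbonylation, closes this last ring and plants C17 on C15 in one operation. Its precursor is a fourteen-membered 2-vinylidene-cycloalkanol carrying the C7–C8 epoxide, and it comes straight from an intramolecular Nozaki–Hiyama allenylation of an epoxy enal/propargylic bromide built from farnesol, so that macrocyclisation itself writes the substrate of the key step. Ester reduction and acetylation finish the synthesis.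

Key step: step 10

Remark on numbering: macrocycles carry cembrane numbering (C1 and C15 = the sp2 carbons of the dihydrofuran, C2 = its CH–O carbon, C16 = its OCH2 carbon, C17 = the CH2OAc carbon, C7/C8 = epoxide carbons); acyclic compounds carry chain numbering from the oxygenated C1 terminus of farnesol.

Assumption: in step 9 the (S,S)-ligand is taken to deliver the (2R)-carbinol; if induction runs the other way, its antipode is used.

Step 1
Reactants: 1 (2E,6E)-farnesol
Product: 2 (2E,6E)-farnesyl tert-butyldimethylsilyl ether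
Conditions: TBSCl, imidazole, DMF, 0 °C → rt
Reagents that add atoms: tert-butyldimethylsilyl chloride, CC(C)(C)[Si](C)(C)Cl
Why: Standard silylation of the primary allylic alcohol gives an ether that later withstands organolithium chemistry and inductively deactivates C2=C3.

Step 2
Reactants: 2 (2E,6E)-farnesyl tert-butyldimethylsilyl ether
Product: 3 (2E,6E,10E)-12-hydroxyfarnesyl tert-butyldimethylsilyl ether
Conditions: SeO2 (cat.), tBuOOH, salicylic acid (cat.), CH2Cl2, rt
Reagents that add atoms: tert-butyl hydroperoxide, CC(C)(C)OO; SeO2, O=[Se]=O (catalytic oxygen carrier)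
Why: Riley-type allylic oxidation (ene reaction, then [2,3]-sigmatropic shift) should attack the most electron-rich, least hindered terminal olefin at its (E)-methyl group, so the new hydroxymethyl group is trans to the chain.

Step 3
Reactants: 3 (2E,6E,10E)-12-hydroxyfarnesyl tert-butyldimethylsilyl ether
Product: 4 (2E,6E,10E)-12-chlorofarnesyl tert-butyldimethylsilyl ether
Conditions: MsCl, LiCl, 2,4,6-collidine, DMF, 0 °C
Reagents that add atoms: lithium chloride, [Li+].[Cl-]
Why: Collington–Meyers chlorination, in situ mesylation followed by SN2 displacement with chloride at the primary allylic carbon, should proceed without allylic transposition and leave the silyl ether untouched.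

Step 4
Reactants: 4 (2E,6E,10E)-12-chlorofarnesyl tert-butyldimethylsilyl ether
Product: 5 (2E,6R,7R,10E)-12-chloro-6,7-epoxyfarnesyl tert-butyldimethylsilyl ether
Conditions: Shi ketone (D-fructose-derived, 30 mol %), KHSO5 (as 2KHSO5·KHSO4·K2SO4, about 1 equiv), K2CO3, Bu4NHSO4, aq. Na2B4O7, MeCN/CH2(OMe)2, 0 °C
Reagents that add atoms: potassium peroxymonosulfate, [K+].[O-]S(=O)(=O)OO
Why: Shi asymmetric epoxidation: the electrophilic dioxirane should select C6=C7, the only trisubstituted olefin not flanked by an allylic heteroatom, and its spiro transition state delivers oxygen to the face that gives the (6R,7R)-epoxide (reagent control), the future C7 and C8.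

Step 5
Reactants: 5 (2E,6R,7R,10E)-12-chloro-6,7-epoxyfarnesyl tert-butyldimethylsilyl ether; 6 propargyl bromide
Product: 9 (2E,6R,7R,10E)-1-[(tert-butyldimethylsilyl)oxy]-6,7-epoxy-3,7,11-trimethylhexadeca-2,10-dien-14-yn-16-ol, via 1,3-dilithiopropyne 7 (not isolated), via lithium acetylide 8 (not isolated)
Conditions: 6, nBuLi (2 equiv per 6), TMEDA, Et2O/hexane, −78 °C; then 5, −78 → 0 °C; then (CH2O)n, rt
Reagents that add atoms: formaldehyde (from paraformaldehyde), C=O
Why: Propargylation with 1,3-dilithiopropyne: the more reactive sp3 terminus of the dianion should displace the allylic chloride by SN2, and the surviving acetylide is then hydroxymethylated by formaldehyde, while the trisubstituted epoxide and the silyl ether are inert to the organolithium at low temperature.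

Step 6
Reactants: 9 (2E,6R,7R,10E)-1-[(tert-butyldimethylsilyl)oxy]-6,7-epoxy-3,7,11-trimethylhexadeca-2,10-dien-14-yn-16-ol
Product: 10 (2E,6R,7R,10E)-16-bromo-6,7-epoxy-3,7,11-trimethylhexadeca-2,10-dien-14-yn-1-yl tert-butyldimethylsilyl ether
Conditions: CBr4, PPh3, 2,6-lutidine (cat.), CH2Cl2, 0 °C
Reagents that add atoms: carbon tetrabromide, BrC(Br)(Br)Br
Why: Appel bromination proceeds by SN2 on the alkoxyphosphonium ion under near-neutral conditions that should leave the epoxide and the silyl ether intact.

Step 7
Reactants: 10 (2E,6R,7R,10E)-16-bromo-6,7-epoxy-3,7,11-trimethylhexadeca-2,10-dien-14-yn-1-yl tert-butyldimethylsilyl ether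
Product: 11 (2E,6R,7R,10E)-16-bromo-6,7-epoxy-3,7,11-trimethylhexadeca-2,10-dien-14-yn-1-ol
Conditions: Et3N·3HF, THF, rt
Reagents that add atoms: none
Why: Desilylation with the weakly acidic, weakly nucleophilic amine trihydrofluoride should free the allylic alcohol without opening the epoxide or displacing the propargylic bromide.

Step 8
Reactants: 11 (2E,6R,7R,10E)-16-bromo-6,7-epoxy-3,7,11-trimethylhexadeca-2,10-dien-14-yn-1-ol
Product: 12 (2E,6R,7R,10E)-16-bromo-6,7-epoxy-3,7,11-trimethylhexadeca-2,10-dien-14-ynal
Conditions: MnO2, CH2Cl2, rt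
Reagents that add atoms: none
Why: MnO2 oxidises only the allylic alcohol and should give the (E)-enal without isomerisation, leaving the propargylic bromide untouched.

Step 9
Reactants: 12 (2E,6R,7R,10E)-16-bromo-6,7-epoxy-3,7,11-trimethylhexadeca-2,10-dien-14-ynal
Product: 13 (2R,3E,7R,8R,11E)-7,8-epoxy-4,8,12-trimethyl-1-vinylidenecyclotetradeca-3,11-dien-2-ol
Conditions: CrCl2, (S,S)-1,8-bis(4-isopropyl-4,5-dihydrooxazol-2-yl)-3,6-diphenylcarbazole, iPr2NEt, THF, rt; slow addition of 12 (final 2 mM); aqueous work-up
Reagents that add atoms: none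
Why: Intramolecular Nozaki–Hiyama allenylation: divalent chromium inserts into the C–Br bond and the alkyl-substituted propargylchromium adds through its γ-carbon (SE2′, six-membered transition state) to the aldehyde, closing the fourteen-membered ring as the exocyclic allene, while the chiral tridentate ligand on chromium differentiates the aldehyde faces to set C2 as (R) and high dilution suppresses oligomerisation.

Step 10
Reactants: 13 (2R,3E,7R,8R,11E)-7,8-epoxy-4,8,12-trimethyl-1-vinylidenecyclotetradeca-3,11-dien-2-ol
Product: 14 methyl (2R,3E,7R,8R,11E)-2,16:7,8-diepoxycembra-1(15),3,11-trien-17-oate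
Conditions: PdCl2(MeCN)2 (10 mol %), p-benzoquinone, NaOAc, CO (1 atm), MeOH/THF, 0 °C → rt
Reagents that add atoms: carbon monoxide, [C-]#[O+]; methanol, CO
Why: Proposed new method: divalent palladium binds the terminal C15=C16 π-bond of the allene, the C2 hydroxyl attacks C16 anti to the metal (5-endo-trig oxypalladation, the only ring closed), and the resulting C15 σ-vinylpalladium inserts CO and is cleaved by methanol to the C17 ester, benzoquinone returning zerovalent palladium to the divalent state. The closest known reaction types are the oxypalladation–methoxycarbonylation of γ-hydroxy allenes, the cyclisation–carbonylation of allenyl ketones, and the 5-endo oxypalladation of 2,3-allenols with allyl halide capture of the same vinylpalladium; CO capture of that intermediate from an α-allenol is the unproven element. No stereocenter is formed and the C2–O bond is never broken, so C2 keeps the configuration set in step 9. The step needs chemoselectivity for the allene over the C3=C4 and C11=C12 trisubstituted olefins and the C7–C8 epoxide, which the stronger binding of allenes to the metal, the proximity of the hydroxyl group and the acetate buffer should secure. Regiochemistry is fixed because the hydroxyl can reach only C16 in a five-membered closure, which places the metal and then the ester carbon on C15.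

Step 11
Reactants: 14 methyl (2R,3E,7R,8R,11E)-2,16:7,8-diepoxycembra-1(15),3,11-trien-17-oate
Product: 15 (2R,3E,7R,8R,11E)-2,16:7,8-diepoxycembra-1(15),3,11-trien-17-ol
Conditions: iBu2AlH, CH2Cl2, −78 °C
Reagents that add atoms: none
Why: 1,2-Reduction of the unsaturated ester by iBu2AlH at low temperature should give the allylic alcohol while the trisubstituted epoxide is not attacked.

Step 12
Reactants: 15 (2R,3E,7R,8R,11E)-2,16:7,8-diepoxycembra-1(15),3,11-trien-17-ol
Product: 16 lobophynin B
Conditions: Ac2O, pyridine, DMAP (cat.), CH2Cl2, 0 °C → rt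
Reagents that add atoms: acetic anhydride, CC(=O)OC(C)=O
Why: DMAP-catalysed acylation of the primary allylic alcohol completes the target under conditions that touch neither the epoxide nor the dihydrofuran.

Compound list

1 | (2E,6E)-farnesol, (2E,6E)-3,7,11-trimethyldodeca-2,6,10-trien-1-ol | CC(C)=CCC/C(C)=C/CC/C(C)=C/CO | starting material
2 | tert-butyl(dimethyl){[(2E,6E)-3,7,11-trimethyldodeca-2,6,10-trien-1-yl]oxy}silane | CC(C)=CCC/C(C)=C/CC/C(C)=C/CO[Si](C)(C)C(C)(C)C | intermediate
3 | (2E,6E,10E)-12-[(tert-butyldimethylsilyl)oxy]-2,6,10-trimethyldodeca-2,6,10-trien-1-ol | OC/C(C)=C/CC/C(C)=C/CC/C(C)=C/CO[Si](C)(C)C(C)(C)C | intermediate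
4 | tert-butyl{[(2E,6E,10E)-12-chloro-3,7,11-trimethyldodeca-2,6,10-trien-1-yl]oxy}dimethylsilane | ClC/C(C)=C/CC/C(C)=C/CC/C(C)=C/CO[Si](C)(C)C(C)(C)C | intermediate
5 | tert-butyl{[(2E,6R,7R,10E)-12-chloro-6,7-epoxy-3,7,11-trimethyldodeca-2,10-dien-1-yl]oxy}dimethylsilane | ClC/C(C)=C/CC[C@@]1(C)O[C@@H]1CC/C(C)=C/CO[Si](C)(C)C(C)(C)C | intermediate
6 | propargyl bromide (3-bromoprop-1-yne) | C#CCBr | starting material
7 | 1,3-dilithiopropyne | [Li]CC#C[Li] | intermediate (not isolated)
8 | lithium acetylide of (2E,6R,7R,10E)-1-[(tert-butyldimethylsilyl)oxy]-6,7-epoxy-3,7,11-trimethylpentadeca-2,10-dien-14-yne | [Li]C#CCC/C(C)=C/CC[C@@]1(C)O[C@@H]1CC/C(C)=C/CO[Si](C)(C)C(C)(C)C | intermediate (not isolated)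
9 | (2E,6R,7R,10E)-1-[(tert-butyldimethylsilyl)oxy]-6,7-epoxy-3,7,11-trimethylhexadeca-2,10-dien-14-yn-16-ol | OCC#CCC/C(C)=C/CC[C@@]1(C)O[C@@H]1CC/C(C)=C/CO[Si](C)(C)C(C)(C)C | intermediate
10 | tert-butyl{[(2E,6R,7R,10E)-16-bromo-6,7-epoxy-3,7,11-trimethylhexadeca-2,10-dien-14-yn-1-yl]oxy}dimethylsilane | BrCC#CCC/C(C)=C/CC[C@@]1(C)O[C@@H]1CC/C(C)=C/CO[Si](C)(C)C(C)(C)C | intermediate
11 | (2E,6R,7R,10E)-16-bromo-6,7-epoxy-3,7,11-trimethylhexadeca-2,10-dien-14-yn-1-ol | BrCC#CCC/C(C)=C/CC[C@@]1(C)O[C@@H]1CC/C(C)=C/CO | intermediate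
12 | (2E,6R,7R,10E)-16-bromo-6,7-epoxy-3,7,11-trimethylhexadeca-2,10-dien-14-ynal | BrCC#CCC/C(C)=C/CC[C@@]1(C)O[C@@H]1CC/C(C)=C/C=O | intermediate
13 | (2R,3E,7R,8R,11E)-7,8-epoxy-4,8,12-trimethyl-1-vinylidenecyclotetradeca-3,11-dien-2-ol (macrocyclic α-hydroxy allene, C1=C15=C16H2) | C=C=C1CC/C(C)=C/CC[C@@]2(C)O[C@@H]2CC/C(C)=C/[C@H]1O | intermediate
14 | methyl (2R,3E,7R,8R,11E)-2,16:7,8-diepoxycembra-1(15),3,11-trien-17-oate (macrocycle-fused methyl 2,5-dihydrofuran-3-carboxylate) | COC(=O)C1=C2CC/C(C)=C/CC[C@@]3(C)O[C@@H]3CC/C(C)=C/[C@H]2OC1 | intermediate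
15 | (2R,3E,7R,8R,11E)-2,16:7,8-diepoxycembra-1(15),3,11-trien-17-ol | OCC1=C2CC/C(C)=C/CC[C@@]3(C)O[C@@H]3CC/C(C)=C/[C@H]2OC1 | intermediate
16 | lobophynin B, (2R,3E,7R,8R,11E)-2,16:7,8-diepoxycembra-1(15),3,11-trien-17-yl acetate | CC(=O)OCC1=C2CC/C(C)=C/CC[C@@]3(C)O[C@@H]3CC/C(C)=C/[C@H]2OC1 | target

Total step count: 12. Longest linear sequence: 12 steps (1 → 16).

Steps most likely to fail

Step 10. The vinylpalladium may be protonated before CO inserts, which would give the dihydrofuran without C17. Acid released during turnover may also solvolyse the epoxide. The fallback uses known chemistry and sets out from 13. Gold-catalysed 5-endo cycloisomerisation in the presence of N-iodosuccinimide (AuCl(PPh3)/AgBF4, CH2Cl2, −20 °C) iodinates the vinylgold intermediate and should give the 15-iodo-2,5-dihydrofuran F1. The iodinating agent is added last and slowly, so that iododeauration outruns iodonium formation at the trisubstituted olefins. Stille coupling of F1 with (tributylstannyl)methanol (Pd(PPh3)4, dioxane, 80 °C) installs C17 as the hydroxymethyl group. The fallback comes back to the route at 15 and so also skips the ester reduction.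

Step 9. Ligand control over the aldehyde faces may be weak under high dilution, so that both C2 epimers form. The fallback sets out from 12. Ligand-free CrCl2 macrocyclisation under the same dilution should give the C2-epimeric allenol mixture F2. Sharpless kinetic resolution follows (Ti(OiPr)4, D-(−)-diisopropyl tartrate, tBuOOH, 4 Å molecular sieves, CH2Cl2, −20 °C, stopped near half conversion). It should epoxidise C3=C4 of the (2S)-epimer much faster and consume it as the epoxy alcohol F3. The allene is a poor partner for the titanium peroxide and is expected to be spared. The untouched (2R)-epimer is recovered, and the fallback comes back to the route at 13.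

Step 4. Site selectivity may be insufficient: a silyl ether deactivates less than an ester, so the dioxirane may also epoxidise C2=C3. The fallback sets out from 1 and places an acetate at C1 for the epoxidation. Acetylation (Ac2O, pyridine) gives (2E,6E)-farnesyl acetate F4. The same allylic oxidation gives the 12-hydroxy acetate F5, and the same chlorination gives the 12-chloro acetate F6. Shi epoxidation, now with an allylic acetate and an allylic chloride flanking C6=C7, should give the (6R,7R)-epoxy acetate F7. Reductive removal of the acetate (iBu2AlH, CH2Cl2, −78 °C) gives the epoxy chloro alcohol F8. Silylation (TBSCl, imidazole) comes back to the route at 5.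

Further compounds

F1 | step 10 | (2R,3E,7R,8R,11E)-15-iodo-2,16:7,8-diepoxy-17-norcembra-1(15),3,11-triene (4-iodo-2,5-dihydrofuran) | IC1=C2CC/C(C)=C/CC[C@@]3(C)O[C@@H]3CC/C(C)=C/[C@H]2OC1
F2 | step 9 | (3E,7R,8R,11E)-7,8-epoxy-4,8,12-trimethyl-1-vinylidenecyclotetradeca-3,11-dien-2-ol, mixture of C2 epimers | C=C=C1CC/C(C)=C/CC[C@@]2(C)O[C@@H]2CC/C(C)=C/C1O
F3 | step 9 | (3R,4R)-3,4-epoxide of the C2 epimer of 13 (3,4:7,8-diepoxy-4,8,12-trimethyl-1-vinylidenecyclotetradec-11-en-2-ol) | C=C=C1CC/C(C)=C/CC[C@@]2(C)O[C@@H]2CC[C@@]3(C)O[C@@H]3[C@@H]1O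
F4 | step 4 | (2E,6E)-farnesyl acetate | CC(C)=CCC/C(C)=C/CC/C(C)=C/COC(C)=O
F5 | step 4 | (2E,6E,10E)-12-hydroxyfarnesyl acetate | OC/C(C)=C/CC/C(C)=C/CC/C(C)=C/COC(C)=O
F6 | step 4 | (2E,6E,10E)-12-chlorofarnesyl acetate | ClC/C(C)=C/CC/C(C)=C/CC/C(C)=C/COC(C)=O
F7 | step 4 | (2E,6R,7R,10E)-12-chloro-6,7-epoxyfarnesyl acetate | ClC/C(C)=C/CC[C@@]1(C)O[C@@H]1CC/C(C)=C/COC(C)=O
F8 | step 4 | (2E,6R,7R,10E)-12-chloro-6,7-epoxy-3,7,11-trimethyldodeca-2,10-dien-1-ol | ClC/C(C)=C/CC[C@@]1(C)O[C@@H]1CC/C(C)=C/CO
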